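Amounts of target grow from the substrate, directly by the uncatalysed step and also by way of the isomer of the product.

in all of them: substrate 0.87 M; catalyst 0.61 mol%; time 30 h
- Wednesday's: temperature 70 °C
- Saturday's: at 70 °C until 6.0 h, from then on at 90 °C
- Tuesday's: temperature 90 °C

    target + catalyst ⇌ isomer of the product + catalyst, rate k1*[catalyst]*[target] forward; the back reaction follows from the equilibrium constant (K1 = 0.161, k1 = 15.3 M⁻¹ h⁻¹, Ea1 = 69.0 kJ mol⁻¹, ΔH1 = −1.00 kJ mol⁻¹)
    substrate ⇌ target (K2 = 0.675, k2 = 0.0250 h⁻¹, Ea2 = 120 kJ mol⁻¹, ΔH2 = −11.0 kJ mol⁻¹)
    isomer of the product ⇌ substrate (k3 = 0.0625 h⁻¹, Ea3 = 125 kJ mol⁻¹)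
    (constants at 70 °C)

- the constants hold at 70 °C; other temperatures follow from the activation energies and enthalpies

* which flask leads in amount of target, in percent of the substrate charged ("all alike" within 1.5 percentage points) (Wednesday's / Saturday's / Tuesday's / all alike)
* how much target is there at the end, in percent of the substrate charged: Wednesday's
* how much target is there at the end, in percent of the substrate charged: Saturday's
* how much target is there at the end, in percent of the substrate charged: Tuesday's

The useful quantity is the count of half-lives, the time in the flask divided by the relaxation half-life of substrate and target, both directions of that step taken together. For Wednesday's flask: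

relaxation rate = forward constant × (1 + 1 / equilibrium constant) = 0.0620 h⁻¹

half-life = ln(2) / rate = 11.2 h

count = time / half-life = 2.69

target ≈ balance share of the pair × (1 − 0.5^count) = 40.3% × (1 − 0.5^count) = 34.0%

The first setting is temperature. At 90 °C, Tuesday's half-life of 0.966 h gives a count of 31.1, far more than Wednesday's, and hardly any of the distance to balance remains. With that half-life short against the time, Tuesday's flask is reckoned to end under thermodynamic control, and its balance is reckoned next:

balance target = K / (1 + K + K × K of the catalysed step) = 33.4% at 90 °C, against 37.8% at 70 °C

Tuesday's flask thus has the lower balance, while Wednesday's estimate stands below its higher balance.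

The second setting is the moment of heating. Saturday's flask has 24.9 half-lives at 90 °C after the change at 6.0 h, so its estimate is Tuesday's balance.

The third setting is the catalyst loading. The catalyst acts on target and isomer, and at 70 °C the substrate feeds the isomer at 0.00679 h⁻¹, less than the 0.0250 h⁻¹ at which it feeds target. This reckoning therefore expects a small effect of loading on target.

Wednesday's estimate exceeds the balance of the hot flasks by 0.60 percentage points, less than the margin, so this reckoning expects all alike.

The forecast gives 33.4%, 33.45% and 33.45% for Wednesday's, Saturday's and Tuesday's, hence all alike: “All three land within 1.5 points”.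

The simulation gives 33.4%, 33.4% and 33.4%, hence all alike. Wednesday's flask is still moving at its count of 2.69, since it holds 37.8% after 300 h, while Tuesday's then holds 33.4%. Tuesday's flask run at 65 °C has for substrate and target an equilibrium constant of 0.715 and a relaxation half-life of 21.5 h. Its count is 1.39, which gives an estimate of 25.8%. That flask holds 26.4% target at 30.0 h, 7.0 points below Tuesday's.

The constants used here stand for no real mixture; the result is computed.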